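A catalyst charged at 0.11 mol% of the substrate cannot hide a share of the charge from an analysis that scatters by 1.5 percentage points, so one number tells us both substrate and target: x, the fraction of substrate left.

| flask | substrate | gas | free catalyst | remark | time |
|---|---|---|---|---|---|
| noon | 0.65 M | 78 mM (held) | 0.11 mol% | run made earlier |  |
| summer | 0.98 M | 78 mM (held) | 0.11 mol% | run made earlier |  |
| dusk | 1.3 M | 78 mM (held) | 0.055 mol% | run made earlier |  |
| flask | 1.3 M | 78 mM (held) | 0.11 mol% |  | 30 min |

| run | time / min | target / % | substrate / % |
|---|---|---|---|
| noon | 1.33 | 8 | 96 |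
| noon | 2.00 | 8 | 88 |
| noon | 3.00 | 14 | 84 |
| noon | 5.00 | 27 | 76 |
| noon | 8.00 | 39 | 61 |
| noon | 12.0 | 57 | 50 |
| noon | 20.0 | 75 | 23 |
| summer | 2.50 | 13 | 87 |
| summer | 5.00 | 25 | 76 |
| summer | 8.00 | 40 | 60 |
| summer | 10.0 | 50 | 50 |
| summer | 12.0 | 55 | 47 |
| summer | 15.0 | 67 | 30 |
| summer | 20.0 | 80 | 16 |
| dusk | 1.33 | 3 | 94 |
| dusk | 2.50 | 12 | 91 |
| dusk | 5.00 | 18 | 82 |
| dusk | 10.0 | 35 | 64 |
| dusk | 20.0 | 64 | 38 |

(scatter of a reading: 1.5 percentage points)

- the analysis behind the earlier runs scatters by 1.5 percentage points, standard deviation
- at the start none of the gas is in solution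

1. the target in the flask at 30 min, as a percentage of the substrate charged
2. the substrate in the flask at 30 min, as a percentage of the substrate charged

In the runs so far, the root of x falls almost in a straight line, and we call the time at which that line reaches zero the emptying time T:

√x = 1 − t/T

The summer run gives 34.1 min from its 10.0 min reading and 33.3 min from its 20.0 min reading, so these two readings lie close to one line. The noon run gives 38.4 min. The dusk run, with half the loading, gives 52.1 min. The flask has the loading of noon and summer, though more substrate than either, and we take the mean of those two values as our estimate of its emptying time, 35.9 min.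

Now the ladder of times for the flask. The line starts x falling at 2/T, so one turn of the catalyst, its turnover time, lasts about 1.18 s, far shorter than the minutes of the run. Next comes the asked 30 min, and then T, which is longer, so our line still leaves some substrate at the reading:

x = (1 − t/T)² = 2.69 %

We therefore expect 97.3 % target. The forecast differs, with 91 % target and 8 % substrate, holding that “the true tail is softer”.

The flask gives 96.1 % target and 3.95 % substrate.

    coupling partner + free catalyst ⇌ catalyst intermediate A (K = 35.0 M⁻¹, k = 5100 M⁻¹ s⁻¹)
    substrate + catalyst intermediate A ⇌ catalyst intermediate B (K = 24.0 M⁻¹, k = 3.10 M⁻¹ s⁻¹)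
    catalyst intermediate B → free catalyst + target (k = 4.90 s⁻¹)
    gas ⇌ coupling partner, rate k4*(csat - [coupling partner]) (kL = 0.0150 s⁻¹)

Read backwards, the flask's substrate gives an emptying time of 37.4 min, against our 35.9 min. Now take the same flask with 0.066 mol% of free catalyst. We place its T between the flask's and the dusk run's, on a logarithmic scale of loading, which gives 47.8 min. The line then leaves 13.9 % substrate at 30 min. That neighbouring flask holds 12.6 % substrate.

The runs were computed with made-up constants, noise included.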